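The ring is opened between the methylene C2 and the bromine-bearing quaternary carbon C3 of the cyclohexane (C1 = CClMe, C4 = CH-chlorovinyl, C6 = CHBr). This cut is chosen because C1–Cl and C6–Br are cis on the ring, which anti addition to a cyclohexene cannot give. On an open chain the pair arises from anti bromochlorination of an E-alkene. Ring-closing metathesis of the fully halogenated triene 7 then joins C2 to C3 in one operation and leaves a C2=C3 alkene poised for Markovnikov hydrobromination. Triene 7 is remodelled (R)-lavandulol: its stereocentre becomes C4, its isopropenyl carbon C3, its prenyl unit C5–C6–C1 and the E-methyl group C2.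

Key step: step 7

Remark on numbering: C1 = C(Cl)CH3, C2 = CH2, C3 = C(Br)CH3, C4 = CH(CH=CHCl), C5 = CH2, C6 = CHBr; open-chain intermediates carry the same labels.
Assumption: (R)-(−)-lavandulol is bought enantiopure (lavender-oil constituent, otherwise obtained by lipase resolution of the cheap racemate).
Assumption: in step 4 the antipode of the amino-alcohol-derived tridentate Schiff base ligand is the one that places bromine on the face of C6 leading to the (2R,3S) product.

Step 1
Reactants: 1 (R)-lavandulol
Product: 2 (R)-lavandulal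
Conditions: Dess–Martin periodinane, CH2Cl2, 0 °C; used crude
Reagents that add atoms: none
Why: Dess–Martin oxidation is fast and non-basic, so the primary alcohol should give the β,γ-unsaturated aldehyde without migration of the isopropenyl double bond or loss of the future C4 stereocentre.

Step 2
Reactants: 2 (R)-lavandulal
Product: 3 (1E,3S)-1-chloro-6-methyl-3-(prop-1-en-2-yl)hepta-1,5-diene
Conditions: CrCl2 (6 equiv), CHCl3 (2 equiv), THF, 65 °C
Reagents that add atoms: chloroform, ClC(Cl)Cl
Why: Takai–Utimoto olefination: the non-basic gem-dichromium species from CHCl3 adds to the aldehyde and eliminates to the E-chloroalkene, and it is run here, before any sp3 carbon–halogen bond exists that divalent chromium could reduce.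

Step 3
Reactants: 3 (1E,3S)-1-chloro-6-methyl-3-(prop-1-en-2-yl)hepta-1,5-diene
Product: 4 (2E,5S,6E)-7-chloro-2-methyl-5-(prop-1-en-2-yl)hepta-2,6-dien-1-ol
Conditions: SeO2 (0.3 equiv), t-BuOOH, salicylic acid (cat.), CH2Cl2, 0 °C to rt
Reagents that add atoms: tert-butyl hydroperoxide, CC(C)(C)OO (oxygen passed on through catalytic SeO2, O=[Se]=O)
Why: Riley allylic oxidation (ene reaction, then [2,3]-sigmatropic shift) attacks the most electron-rich, trisubstituted alkene and oxidises its E-methyl group, which turns that carbon into C2 and fixes the geometry with C2 trans to C5.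

Step 4
Reactants: 4 (2E,5S,6E)-7-chloro-2-methyl-5-(prop-1-en-2-yl)hepta-2,6-dien-1-ol
Product: 5 (2R,3S,5S,6E)-3-bromo-2,7-dichloro-2-methyl-5-(prop-1-en-2-yl)hept-6-en-1-ol
Conditions: NBS, ClTi(OiPr)3, chiral tridentate Schiff base ligand (20 mol %), hexanes, −20 °C
Reagents that add atoms: N-bromosuccinimide, O=C1CCC(=O)N1Br; chlorotitanium triisopropoxide, CC(C)O[Ti](Cl)(OC(C)C)OC(C)C
Why: Titanium-mediated catalytic asymmetric bromochlorination of allylic alcohols: the bound alkoxide restricts bromonium formation to the neighbouring alkene and the ligand picks its face (C6), chloride opens it anti at the tertiary carbon (Markovnikov, C1), and anti addition to the E-alkene gives the C1/C6 relationship that becomes cis on the ring.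

Step 5
Reactants: 5 (2R,3S,5S,6E)-3-bromo-2,7-dichloro-2-methyl-5-(prop-1-en-2-yl)hept-6-en-1-ol
Product: 6 (2R,3S,5S,6E)-3-bromo-2,7-dichloro-2-methyl-5-(prop-1-en-2-yl)hept-6-enal
Conditions: Dess–Martin periodinane, CH2Cl2, 0 °C to rt
Reagents that add atoms: none
Why: Dess–Martin oxidation avoids base, which would close the chlorohydrin to an epoxide, and the α-carbon C1 is fully substituted, so the α-chloro aldehyde cannot epimerise.

Step 6
Reactants: 6 (2R,3S,5S,6E)-3-bromo-2,7-dichloro-2-methyl-5-(prop-1-en-2-yl)hept-6-enal
Product: 7 (1E,3S,5S,6R)-5-bromo-1,6-dichloro-6-methyl-3-(prop-1-en-2-yl)octa-1,7-diene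
Conditions: Ph3PCH3Br, KN(SiMe3)2, THF, −78 to 0 °C
Reagents that add atoms: methyltriphenylphosphonium bromide, C[P+](c1ccccc1)(c1ccccc1)c1ccccc1.[Br-]
Why: Wittig methylenation: addition of the unhindered ylide to the non-enolisable aldehyde at low temperature should outrun E2 loss of HBr or HCl and turns C2 into the vinyl carbon needed for ring closure.

Step 7
Reactants: 7 (1E,3S,5S,6R)-5-bromo-1,6-dichloro-6-methyl-3-(prop-1-en-2-yl)octa-1,7-diene
Product: 8 (3R,4S,6S)-4-bromo-3-chloro-6-[(E)-2-chloroethenyl]-1,3-dimethylcyclohex-1-ene
Conditions: second-generation Hoveyda–Grubbs catalyst, RuCl2(H2IMes)(=CH-2-iPrOC6H4) (5 mol %), toluene (high dilution), 40 °C, argon sparge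
Reagents that add atoms: none
Why: Chauvin mechanism: the catalyst exchanges its carbene with the only monosubstituted alkene (C2H=CH2), the C2 alkylidene adds in a [2+2] sense to the 1,1-disubstituted C3=CH2 alkene, and cycloreversion of the ruthenacyclobutane delivers the C2=C3 bond and, after turnover, ethene. The closest known reaction type is ring-closing metathesis of 1,7-dienes that pair a vinyl with an isopropenyl group to give 1-methylcyclohexenes. One ring is closed, the six-membered carbocycle C1–C6, and the closure is helped by the fully substituted C1 (gem-dialkyl effect). No stereocentre is created: C1, C4 and C6 are spectators and the neutral conditions leave all carbon–halogen bonds in place, so the open-chain anti relationship of Cl and Br is folded into the cis ring relationship. The selectivity needed is chemoselectivity between the isopropenyl and the E-chlorovinyl group on C4, both of which could close a six-membered ring; the electron-poor 1,2-disubstituted chloroalkene is a sluggish partner that would have to release an unfavourable chloromethylidene, so closure on the isopropenyl group should win. The tertiary allylic chloride 8 is kept in aprotic media, passed only through neutral alumina and used at once.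

Step 8
Reactants: 8 (3R,4S,6S)-4-bromo-3-chloro-6-[(E)-2-chloroethenyl]-1,3-dimethylcyclohex-1-ene
Product: 9 (1R,2S,4S,5R)-1,4-dibromo-5-chloro-2-[(E)-2-chloroethenyl]-1,5-dimethylcyclohexane (target)
Conditions: Co(acac)2 (25 mol %), t-BuOOH (25 mol %), Ph(iPrO)SiH2, TsBr, CH2Cl2, 0 °C
Reagents that add atoms: 4-methylbenzenesulfonyl bromide (TsBr), Cc1ccc(cc1)S(=O)(=O)Br
Why: Metal-hydride hydrogen-atom-transfer (MHAT) Markovnikov hydrobromination: cobalt hydride gives H to C2 of the more reactive trisubstituted alkene, and the planar tertiary C3 radical takes bromine from bulky TsBr on the face opposite the axial C1–Cl and the C4 side chain. This sets C3 with Br trans to both, and the aprotic radical conditions avoid ionisation of the allylic chloride and hydride shifts from C4.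

Compound list
1 | (R)-(−)-lavandulol, (2R)-5-methyl-2-(prop-1-en-2-yl)hex-4-en-1-ol | CC(C)=CC[C@@H](CO)C(C)=C | starting material
2 | (R)-lavandulal, (2R)-5-methyl-2-(prop-1-en-2-yl)hex-4-enal | CC(C)=CC[C@@H](C=O)C(C)=C | intermediate
3 | (1E,3S)-1-chloro-6-methyl-3-(prop-1-en-2-yl)hepta-1,5-diene | CC(C)=CC[C@@H](/C=C/Cl)C(C)=C | intermediate
4 | (2E,5S,6E)-7-chloro-2-methyl-5-(prop-1-en-2-yl)hepta-2,6-dien-1-ol | OC/C(C)=C/C[C@@H](/C=C/Cl)C(C)=C | intermediate
5 | (2R,3S,5S,6E)-3-bromo-2,7-dichloro-2-methyl-5-(prop-1-en-2-yl)hept-6-en-1-ol | OC[C@@](C)(Cl)[C@@H](Br)C[C@@H](/C=C/Cl)C(C)=C | intermediate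
6 | (2R,3S,5S,6E)-3-bromo-2,7-dichloro-2-methyl-5-(prop-1-en-2-yl)hept-6-enal | O=C[C@@](C)(Cl)[C@@H](Br)C[C@@H](/C=C/Cl)C(C)=C | intermediate
7 | (1E,3S,5S,6R)-5-bromo-1,6-dichloro-6-methyl-3-(prop-1-en-2-yl)octa-1,7-diene | C=C[C@@](C)(Cl)[C@@H](Br)C[C@@H](/C=C/Cl)C(C)=C | intermediate
8 | (3R,4S,6S)-4-bromo-3-chloro-6-[(E)-2-chloroethenyl]-1,3-dimethylcyclohex-1-ene | C[C@@]1(Cl)C=C(C)[C@H](/C=C/Cl)C[C@@H]1Br | intermediate
9 | (1R,2S,4S,5R)-1,4-dibromo-5-chloro-2-[(E)-2-chloroethenyl]-1,5-dimethylcyclohexane | C[C@@]1(Cl)C[C@@](C)(Br)[C@H](/C=C/Cl)C[C@@H]1Br | target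

Total step count: 8. Longest linear sequence: 8 steps (1 to 9).

Steps most likely to fail

Step 7.
- What may go wrong: carbene loading at the vinyl group next to quaternary C1 may be slow. The catalyst would then be consumed at the chlorovinyl group, and long heating would invite 1,3-transposition of the allylic chloride.
- Fallback (relay ring-closing metathesis): it sets out from 6 and comes back at 8. Wittig reaction of 6 with the ylide from hex-5-en-1-yltriphenylphosphonium bromide and KN(SiMe3)2 gives (1E,3S,5S,6R,7Z)-5-bromo-1,6-dichloro-6-methyl-3-(prop-1-en-2-yl)trideca-1,7,12-triene F1.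
- Why it helps: the catalyst loads on the unhindered terminal alkene, expels cyclopentene and is thereby delivered intramolecularly to C2. Closure onto the isopropenyl group can then run at room temperature.

Step 8.
- What may go wrong: facial selectivity at the planar C3 radical may be poor, hydrogen-atom transfer to the chlorovinyl group may compete, and transfer to the hindered ring alkene may be slow.
- Fallback (polar hydrobromination): it sets out from 8 and comes back at 9. Anhydrous HBr is added in pentane at −78 °C, a termolecular anti addition in a non-ionising medium. The proton goes to C2 on the face of C1–Cl and bromide to C3 on the opposite face. This fallback makes no new compound (F0).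

Step 4.
- What may go wrong: chloride may be delivered to the wrong carbon, face control by the catalyst may be poor, or the bromonium ion may be captured by the isopropenyl group.
- Fallback (a stereospecific sequence): it sets out from 4 and comes back at 5.
  - Sharpless asymmetric epoxidation (Ti(OiPr)4, D-(−)-diethyl tartrate, t-BuOOH, CH2Cl2, −20 °C) gives the (2R,3R)-epoxy alcohol F2.
  - Li2NiBr4 in THF opens it at the secondary carbon C6 with inversion to the bromodiol F3.
  - TBSCl and imidazole give the primary silyl ether F4.
  - 1-Chloro-N,N,2-trimethylpropenylamine in CH2Cl2 replaces the tertiary hydroxyl by chloride with retention. It does so through the C6 bromonium ion, which is reachable in the open chain and is opened at tertiary C1. This gives the silyl-protected bromochloride F5.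
  - HF·pyridine then releases 5.

Further compounds
F1 | step 7 | (1E,3S,5S,6R,7Z)-5-bromo-1,6-dichloro-6-methyl-3-(prop-1-en-2-yl)trideca-1,7,12-triene | C=CCCC/C=C\[C@@](C)(Cl)[C@@H](Br)C[C@@H](/C=C/Cl)C(C)=C
F0 | step 8 | none | none
F2 | step 4 | [(2R,3R)-3-[(2S,3E)-4-chloro-2-(prop-1-en-2-yl)but-3-en-1-yl]-2-methyloxiran-2-yl]methanol | OC[C@@]1(C)O[C@@H]1C[C@@H](/C=C/Cl)C(C)=C
F3 | step 4 | (2R,3S,5S,6E)-3-bromo-7-chloro-2-methyl-5-(prop-1-en-2-yl)hept-6-ene-1,2-diol | OC[C@@](C)(O)[C@@H](Br)C[C@@H](/C=C/Cl)C(C)=C
F4 | step 4 | (2R,3S,5S,6E)-3-bromo-1-[(tert-butyldimethylsilyl)oxy]-7-chloro-2-methyl-5-(prop-1-en-2-yl)hept-6-en-2-ol | CC(C)(C)[Si](C)(C)OC[C@@](C)(O)[C@@H](Br)C[C@@H](/C=C/Cl)C(C)=C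
F5 | step 4 | tert-butyl{[(2R,3S,5S,6E)-3-bromo-2,7-dichloro-2-methyl-5-(prop-1-en-2-yl)hept-6-en-1-yl]oxy}dimethylsilane | CC(C)(C)[Si](C)(C)OC[C@@](C)(Cl)[C@@H](Br)C[C@@H](/C=C/Cl)C(C)=C
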